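The target is cut at the tetralin C1–C8a bond (C1 bears biaryl ring C, C8a belongs to arene D), which turns both halves of the dimer into the same 2-aryl-4-benzyl-4-hydroxy-3-(hydroxymethyl)oxolane. The key step exploits the free phenol of ring C para to oxolane C2: acid expels O1 to give a p-quinone methide, and C6 of the 4-hydroxy-3-methoxybenzyl ring adds to it, closing the carbocycle and setting C1 in one operation. Its precursor is the 5,5'-linked bis-oxolane whose ring B phenol is a mesylate, so only one oxolane can ionise. Each half is made from an (S)-malic acid lactone and 5-bromovanillin, and a Suzuki coupling joins them.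

Key step: step 18

Labels: ring A = 3-hydroxy-4-methoxybenzyl ring; ring B = biaryl ring carrying the surviving oxolane; ring C = biaryl ring on the tetralin; ring D = tetralin arene. Oxolane atoms are O1, C2 (aryl), C3 (CH2OH), C4 (OH, benzyl), C5; the tetralin is numbered from the carbon bearing ring C.

Check of structures: both oxolanes are (2S,3R,4S) and the tetralin is (1S,2S,3S); target, key-step substrate and key-step product agree with one another and need no correction.

Design remark: an oxolane whose 2-aryl group carries a para mesylate cannot be closed by benzylic ionisation, and a biaryl dialdehyde cannot tell two different lactones apart. Each half is therefore built separately on 5-bromovanillin, each oxolane is closed while its para phenol is free, the mesylate is put on ring B afterwards, and the halves are joined by cross-coupling.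

Assumption: the two O-benzylated benzyl alcohols and 5-bromovanillin are bought. The carbinol and tetrahydropyranyl acetal centres of the aldol adducts and tetraols are carried as mixtures, because ring closure erases both.

Step 1
Reactants: 1 (S)-malic acid
Product: 2 2-[(2S,4S)-2-tert-butyl-5-oxo-1,3-dioxolan-4-yl]acetic acid (tert-butyl and CH2CO2H cis)
Conditions: t-BuCHO, p-TsOH·H2O (cat.), H2SO4 (cat.), pentane, reflux, Dean–Stark; recrystallisation
Reagents that add atoms: pivalaldehyde, CC(C)(C)C=O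
Why: Acid-catalysed acetalisation of the α-hydroxy acid unit gives the 1,3-dioxolan-4-one, the new acetal centre settling cis to the side chain under thermodynamic control relative to the untouched malate carbon, and crystallisation should secure the pure cis isomer.

Step 2
Reactants: 3 4-(benzyloxy)-3-methoxybenzyl alcohol
Product: 4 4-(benzyloxy)-3-methoxybenzyl bromide
Conditions: PBr3 (0.4 equiv), Et2O, 0 °C; used crude
Reagents that add atoms: phosphorus tribromide, BrP(Br)Br
Why: Bromination of an electron-rich benzylic alcohol through its phosphite ester is fast at 0 °C and leaves the aryl benzyl ether untouched.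

Step 3
Reactants: 2 2-[(2S,4S)-2-tert-butyl-5-oxo-1,3-dioxolan-4-yl]acetic acid, 4 4-(benzyloxy)-3-methoxybenzyl bromide
Product: 5 2-[(2S,4S)-4-(4-benzyloxy-3-methoxybenzyl)-2-tert-butyl-5-oxo-1,3-dioxolan-4-yl]acetic acid
Conditions: LiN(SiMe3)2 (2.1 equiv), THF, −78 °C; then 4, −78 → −20 °C; cold 1 M HCl
Reagents that add atoms: none
Why: Alkylation of the lithium carboxylate–enolate dianion (self-regeneration of stereocentres) takes the benzyl bromide on the enolate face anti to the tert-butyl group, so the arylmethyl group enters where the hydrogen was and the quaternary centre forms as (S) with retention.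

Step 4
Reactants: 5 2-[(2S,4S)-4-(4-benzyloxy-3-methoxybenzyl)-2-tert-butyl-5-oxo-1,3-dioxolan-4-yl]acetic acid
Product: 7 (4S)-4-(4-benzyloxy-3-methoxybenzyl)-4-hydroxyoxolan-2-one, via dihydroxy acid 6 (not isolated)
Conditions: LiBH4 (3 equiv), THF, 0 °C → rt; then 2 M HCl, rt
Reagents that add atoms: none
Why: Chemoselective hydride reduction in which LiBH4 reduces the activated dioxolanone carbonyl but not the lithium carboxylate, the hemiacetal collapses with loss of pivalaldehyde (reduced on to neopentyl alcohol), and on acidification γ-hydroxy acid 6 lactonises without touching the quaternary centre.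

Step 5
Reactants: 8 3-(benzyloxy)-4-methoxybenzyl alcohol
Product: 9 3-(benzyloxy)-4-methoxybenzyl bromide
Conditions: PBr3 (0.4 equiv), Et2O, 0 °C; used crude
Reagents that add atoms: phosphorus tribromide, BrP(Br)Br
Why: The same phosphite-mediated benzylic bromination as in step 2 applies to the isomeric alcohol.

Step 6
Reactants: 2 2-[(2S,4S)-2-tert-butyl-5-oxo-1,3-dioxolan-4-yl]acetic acid, 9 3-(benzyloxy)-4-methoxybenzyl bromide
Product: 10 2-[(2S,4S)-4-(3-benzyloxy-4-methoxybenzyl)-2-tert-butyl-5-oxo-1,3-dioxolan-4-yl]acetic acid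
Conditions: LiN(SiMe3)2 (2.1 equiv), THF, −78 °C; then 9, −78 → −20 °C; cold 1 M HCl
Reagents that add atoms: none
Why: As in step 3, dianion alkylation anti to the tert-butyl group should give the (S) quaternary centre with retention.

Step 7
Reactants: 10 2-[(2S,4S)-4-(3-benzyloxy-4-methoxybenzyl)-2-tert-butyl-5-oxo-1,3-dioxolan-4-yl]acetic acid
Product: 12 (4S)-4-(3-benzyloxy-4-methoxybenzyl)-4-hydroxyoxolan-2-one, via dihydroxy acid 11 (not isolated)
Conditions: LiBH4 (3 equiv), THF, 0 °C → rt; then 2 M HCl, rt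
Reagents that add atoms: none
Why: As in step 4, borohydride reduces only the dioxolanone carbonyl and acid closes γ-hydroxy acid 11 to the β-hydroxy-γ-butyrolactone.

Step 8
Reactants: 13 5-bromovanillin
Product: 14 3-bromo-5-methoxy-4-(oxan-2-yloxy)benzaldehyde (racemic at the acetal carbon)
Conditions: 3,4-dihydro-2H-pyran (2 equiv), PPTS (cat.), CH2Cl2, rt
Reagents that add atoms: 3,4-dihydro-2H-pyran, C1=COCCC1
Why: Acid-catalysed addition of the phenol to the enol ether (tetrahydropyranylation) masks it as an acetal that is inert to enolates and hydride but falls off in weak aqueous acid.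

Step 9
Reactants: 7 (4S)-4-(4-benzyloxy-3-methoxybenzyl)-4-hydroxyoxolan-2-one, 14 3-bromo-5-methoxy-4-(oxan-2-yloxy)benzaldehyde
Product: 15 (3R,4S)-4-(4-benzyloxy-3-methoxybenzyl)-3-{[3-bromo-5-methoxy-4-(oxan-2-yloxy)phenyl](hydroxy)methyl}-4-hydroxyoxolan-2-one (carbinol and acetal centres as mixtures)
Conditions: LiN(i-Pr)2 (2.1 equiv), THF, −78 °C; then 14 (1.1 equiv), −78 °C; AcOH quench at −78 °C
Reagents that add atoms: none
Why: Aldol addition of the alkoxide–enolate dianion of a β-hydroxy-γ-butyrolactone, in which the aldehyde should bond to C3 anti to the larger arylmethyl group, on the face of the small lithium alkoxide that can also bind the aldehyde, setting C3 as R, while the carbinol centre is left uncontrolled because step 10 erases it.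

Step 10
Reactants: 15 (3R,4S)-4-(4-benzyloxy-3-methoxybenzyl)-3-{[3-bromo-5-methoxy-4-(oxan-2-yloxy)phenyl](hydroxy)methyl}-4-hydroxyoxolan-2-one
Product: 19 4-[(2S,3R,4S)-4-(4-benzyloxy-3-methoxybenzyl)-4-hydroxy-3-(hydroxymethyl)oxolan-2-yl]-2-bromo-6-methoxyphenol, via tetraol 16 (not isolated), via phenol tetraol 17 (not isolated), via quinone methide 18 (not isolated)
Conditions: LiBH4 (3 equiv), THF, 0 °C → rt; then AcOH–THF–H2O (4:2:1), 45 °C
Reagents that add atoms: none
Why: Lactone reduction gives tetraol 16, aqueous acetic acid removes the aryl acetal, and the p-hydroxybenzylic alcohol of 17 ionises to p-quinone methide 18, which the primary hydroxyl on the quaternary carbinol captures in a reversible 5-exo-trig oxa-Michael closure, so both carbinol epimers should converge on the 2,3-trans oxolane (C2 S), while the weak acid leaves the methide unprotonated and Friedel–Crafts attack by the benzyl ring should not compete.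

Step 11
Reactants: 19 4-[(2S,3R,4S)-4-(4-benzyloxy-3-methoxybenzyl)-4-hydroxy-3-(hydroxymethyl)oxolan-2-yl]-2-bromo-6-methoxyphenol
Product: 20 (3S,4R,5S)-3-(4-benzyloxy-3-methoxybenzyl)-5-(4-benzyloxy-3-bromo-5-methoxyphenyl)-4-(hydroxymethyl)oxolan-3-ol
Conditions: BnBr (1.1 equiv), K2CO3, DMF, rt
Reagents that add atoms: benzyl bromide, BrCc1ccccc1
Why: Williamson etherification in which carbonate deprotonates only the phenol, so it alone is benzylated, which blocks quinone methide formation and sulfonyl migration in the basic steps that follow.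

Step 12
Reactants: 20 (3S,4R,5S)-3-(4-benzyloxy-3-methoxybenzyl)-5-(4-benzyloxy-3-bromo-5-methoxyphenyl)-4-(hydroxymethyl)oxolan-3-ol
Product: 21 (3S,4R,5S)-3-(4-benzyloxy-3-methoxybenzyl)-5-[4-benzyloxy-3-methoxy-5-(4,4,5,5-tetramethyl-1,3,2-dioxaborolan-2-yl)phenyl]-4-(hydroxymethyl)oxolan-3-ol
Conditions: B2pin2 (1.5 equiv), PdCl2(dppf) (5 mol %; dppf = 1,1'-bis(diphenylphosphino)ferrocene), KOAc (3 equiv), 1,4-dioxane, 90 °C
Reagents that add atoms: bis(pinacolato)diboron, CC1(C)OB(OC1(C)C)B1OC(C)(C)C(C)(C)O1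
Why: Miyaura borylation of the aryl bromide tolerates free alcohols, and the weak acetate base should suppress biaryl homocoupling.

Step 13
Reactants: 12 (4S)-4-(3-benzyloxy-4-methoxybenzyl)-4-hydroxyoxolan-2-one, 14 3-bromo-5-methoxy-4-(oxan-2-yloxy)benzaldehyde
Product: 22 (3R,4S)-4-(3-benzyloxy-4-methoxybenzyl)-3-{[3-bromo-5-methoxy-4-(oxan-2-yloxy)phenyl](hydroxy)methyl}-4-hydroxyoxolan-2-one (carbinol and acetal centres as mixtures)
Conditions: LiN(i-Pr)2 (2.1 equiv), THF, −78 °C; then 14 (1.1 equiv), −78 °C; AcOH quench at −78 °C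
Reagents that add atoms: none
Why: The same dianion aldol addition as in step 9 should place the new bond at C3 anti to the arylmethyl group (C3 R).

Step 14
Reactants: 22 (3R,4S)-4-(3-benzyloxy-4-methoxybenzyl)-3-{[3-bromo-5-methoxy-4-(oxan-2-yloxy)phenyl](hydroxy)methyl}-4-hydroxyoxolan-2-one
Product: 26 4-[(2S,3R,4S)-4-(3-benzyloxy-4-methoxybenzyl)-4-hydroxy-3-(hydroxymethyl)oxolan-2-yl]-2-bromo-6-methoxyphenol, via tetraol 23 (not isolated), via phenol tetraol 24 (not isolated), via quinone methide 25 (not isolated)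
Conditions: LiBH4 (3 equiv), THF, 0 °C → rt; then AcOH–THF–H2O (4:2:1), 45 °C
Reagents that add atoms: none
Why: As in step 10, reduction, acetal cleavage and reversible 5-exo-trig capture of quinone methide 25 by the primary hydroxyl should deliver the 2,3-trans oxolane (C2 S) from either carbinol epimer.

Step 15
Reactants: 26 4-[(2S,3R,4S)-4-(3-benzyloxy-4-methoxybenzyl)-4-hydroxy-3-(hydroxymethyl)oxolan-2-yl]-2-bromo-6-methoxyphenol
Product: 27 2-bromo-4-[(2S,3R,4S)-4-(3-benzyloxy-4-methoxybenzyl)-4-hydroxy-3-(hydroxymethyl)oxolan-2-yl]-6-methoxyphenyl methanesulfonate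
Conditions: MsCl (1.05 equiv), K2CO3 (2 equiv), acetone, 0 °C
Reagents that add atoms: methanesulfonyl chloride, CS(=O)(=O)Cl
Why: Chemoselective O-sulfonylation in which only the phenol, acidified by the ortho bromine, is converted to its potassium salt, and this phenoxide is sulfonylated far faster than the neutral primary and tertiary alcohols.

Step 16
Reactants: 21 (3S,4R,5S)-3-(4-benzyloxy-3-methoxybenzyl)-5-[4-benzyloxy-3-methoxy-5-(4,4,5,5-tetramethyl-1,3,2-dioxaborolan-2-yl)phenyl]-4-(hydroxymethyl)oxolan-3-ol, 27 2-bromo-4-[(2S,3R,4S)-4-(3-benzyloxy-4-methoxybenzyl)-4-hydroxy-3-(hydroxymethyl)oxolan-2-yl]-6-methoxyphenyl methanesulfonate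
Product: 28 5,5'-linked bis-oxolane, both oxolanes (2S,3R,4S): ring B O-mesyl with the 3-benzyloxy-4-methoxybenzyl oxolane, ring C O-benzyl with the 4-benzyloxy-3-methoxybenzyl oxolane
Conditions: Pd(OAc)2 (5 mol %), SPhos (2-dicyclohexylphosphino-2',6'-dimethoxybiphenyl, 10 mol %), K3PO4 (3 equiv), 1,4-dioxane–H2O (5:1), 80 °C
Reagents that add atoms: none
Why: Suzuki–Miyaura coupling in which zerovalent palladium inserts into the C–Br bond of the electron-poor mesylate-bearing ring and leaves the C–OMs bond alone, the bulky biaryl phosphine copes with one ortho oxygen substituent on each partner, and the new axis is no stereoelement because only two ortho positions are substituted.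

Step 17
Reactants: 28 tri-O-benzyl bis-oxolane mesylate
Product: 29 bis-oxolane with free phenols on rings A, C and D and the ring B mesylate (both oxolanes (2S,3R,4S))
Conditions: H2 (1 atm), Pd/C (10 wt %), EtOAc–MeOH, rt
Reagents that add atoms: none
Why: Hydrogenolysis of the three aryl benzyl ethers under neutral conditions at 1 atm should be much faster than cleavage of the cyclic benzylic ethers or of the aryl mesylate, and the neutral medium gives the mesyl group no chance to migrate to the neighbouring ring C phenol.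

Step 18
Reactants: 29 bis-oxolane with free phenols on rings A, C and D and the ring B mesylate
Product: 31 ring B mesylate of the target ((1S,2S,3S) tetralin on ring C, (2S,3R,4S) oxolane on ring B), via quinone methide 30 (not isolated)
Conditions: CF3CO2H (10 vol %), CH2Cl2–MeCN (1:1), 0 °C → rt; aq. NaHCO3 work-up
Reagents that add atoms: none
Why: Acid protonates O1 of the oxolane on ring C and the free para phenol pushes out the C2–O1 bond, giving p-quinone methide 30 and freeing the former C5 oxygen as a hydroxymethyl group; the protonated methide carbon is then attacked by C6 of the 4-hydroxy-3-methoxybenzyl ring, and rearomatisation makes the C1–C8a bond permanent. The closest known reaction type is the acid-mediated isomerisation of 2-(4-hydroxyaryl)-4-benzyloxolane lignans into 1-aryltetralins (olivil to cycloolivil). The six-membered carbocycle closes in a 6-exo-trig Friedel–Crafts mode with respect to the exocyclic methide double bond. The new C1 centre (S) is controlled by the existing C2 and C3 centres through a half-chair transition state in which the ring C aryl group and both hydroxymethyl groups are pseudo-equatorial, which puts the C1 aryl trans to the C2 hydroxymethyl group. Site selectivity between the two oxolanes is secured by the ring B mesylate, which takes away the phenol push para to the other benzylic ether, so that oxolane stays closed. Regioselectivity on ring D is secured by the methoxy group para to the attacking carbon, the only other position within reach being flanked by the benzylic carbon and the methoxy group.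

Step 19
Reactants: 31 ring B mesylate of the target
Product: 32 CNP0252244.1 (target)
Conditions: KOH (10 equiv), MeOH–H2O (4:1), 60 °C, Ar; then 1 M HCl to pH 5
Reagents that add atoms: none
Why: Hydroxide cleaves the S–O bond of the aryl mesylate and releases the phenoxide, no stereocentre or ether in the molecule is base-sensitive, and exclusion of air protects the electron-rich phenoxides.

Compound list
1 | (S)-malic acid | O[C@@H](CC(=O)O)C(=O)O | starting material
2 | 2-[(2S,4S)-2-tert-butyl-5-oxo-1,3-dioxolan-4-yl]acetic acid | CC(C)(C)[C@H]1O[C@@H](CC(=O)O)C(=O)O1 | intermediate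
3 | 4-(benzyloxy)-3-methoxybenzyl alcohol | COc1cc(CO)ccc1OCc1ccccc1 | starting material
4 | 4-(benzyloxy)-3-methoxybenzyl bromide | COc1cc(CBr)ccc1OCc1ccccc1 | intermediate
5 | 2-[(2S,4S)-4-(4-benzyloxy-3-methoxybenzyl)-2-tert-butyl-5-oxo-1,3-dioxolan-4-yl]acetic acid | CC(C)(C)[C@H]1O[C@@](Cc2ccc(OCc3ccccc3)c(OC)c2)(CC(=O)O)C(=O)O1 | intermediate
6 | (3S)-3-(4-benzyloxy-3-methoxybenzyl)-3,4-dihydroxybutanoic acid (not isolated) | COc1cc(C[C@@](O)(CO)CC(=O)O)ccc1OCc1ccccc1 | intermediate
7 | (4S)-4-(4-benzyloxy-3-methoxybenzyl)-4-hydroxyoxolan-2-one | COc1cc(C[C@@]2(O)COC(=O)C2)ccc1OCc1ccccc1 | intermediate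
8 | 3-(benzyloxy)-4-methoxybenzyl alcohol | COc1ccc(CO)cc1OCc1ccccc1 | starting material
9 | 3-(benzyloxy)-4-methoxybenzyl bromide | COc1ccc(CBr)cc1OCc1ccccc1 | intermediate
10 | 2-[(2S,4S)-4-(3-benzyloxy-4-methoxybenzyl)-2-tert-butyl-5-oxo-1,3-dioxolan-4-yl]acetic acid | CC(C)(C)[C@H]1O[C@@](Cc2ccc(OC)c(OCc3ccccc3)c2)(CC(=O)O)C(=O)O1 | intermediate
11 | (3S)-3-(3-benzyloxy-4-methoxybenzyl)-3,4-dihydroxybutanoic acid (not isolated) | COc1ccc(C[C@@](O)(CO)CC(=O)O)cc1OCc1ccccc1 | intermediate
12 | (4S)-4-(3-benzyloxy-4-methoxybenzyl)-4-hydroxyoxolan-2-one | COc1ccc(C[C@@]2(O)COC(=O)C2)cc1OCc1ccccc1 | intermediate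
13 | 5-bromovanillin (3-bromo-4-hydroxy-5-methoxybenzaldehyde) | COc1cc(C=O)cc(Br)c1O | starting material
14 | 3-bromo-5-methoxy-4-(oxan-2-yloxy)benzaldehyde (racemic acetal) | COc1cc(C=O)cc(Br)c1OC1CCCCO1 | intermediate
15 | (3R,4S)-4-(4-benzyloxy-3-methoxybenzyl)-3-{[3-bromo-5-methoxy-4-(oxan-2-yloxy)phenyl](hydroxy)methyl}-4-hydroxyoxolan-2-one (carbinol and acetal centres mixed) | COc1cc(C[C@@]2(O)COC(=O)[C@@H]2C(O)c2cc(OC)c(OC3CCCCO3)c(Br)c2)ccc1OCc1ccccc1 | intermediate
16 | (2R,3S)-3-(4-benzyloxy-3-methoxybenzyl)-2-{[3-bromo-5-methoxy-4-(oxan-2-yloxy)phenyl](hydroxy)methyl}butane-1,3,4-triol (not isolated) | COc1cc(C[C@@](O)(CO)[C@H](CO)C(O)c2cc(OC)c(OC3CCCCO3)c(Br)c2)ccc1OCc1ccccc1 | intermediate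
17 | (2R,3S)-3-(4-benzyloxy-3-methoxybenzyl)-2-[(3-bromo-4-hydroxy-5-methoxyphenyl)(hydroxy)methyl]butane-1,3,4-triol (not isolated) | COc1cc(C[C@@](O)(CO)[C@H](CO)C(O)c2cc(OC)c(O)c(Br)c2)ccc1OCc1ccccc1 | intermediate
18 | 4-[(2S,3S)-3-(4-benzyloxy-3-methoxybenzyl)-3,4-dihydroxy-2-(hydroxymethyl)butylidene]-2-bromo-6-methoxycyclohexa-2,5-dien-1-one (not isolated; alkene geometry open) | COC1=CC(=C[C@@H](CO)[C@](O)(CO)Cc2ccc(OCc3ccccc3)c(OC)c2)C=C(Br)C1=O | intermediate
19 | 4-[(2S,3R,4S)-4-(4-benzyloxy-3-methoxybenzyl)-4-hydroxy-3-(hydroxymethyl)oxolan-2-yl]-2-bromo-6-methoxyphenol | COc1cc(C[C@@]2(O)CO[C@H](c3cc(OC)c(O)c(Br)c3)[C@H]2CO)ccc1OCc1ccccc1 | intermediate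
20 | (3S,4R,5S)-3-(4-benzyloxy-3-methoxybenzyl)-5-(4-benzyloxy-3-bromo-5-methoxyphenyl)-4-(hydroxymethyl)oxolan-3-ol | COc1cc(C[C@@]2(O)CO[C@H](c3cc(OC)c(OCc4ccccc4)c(Br)c3)[C@H]2CO)ccc1OCc1ccccc1 | intermediate
21 | (3S,4R,5S)-3-(4-benzyloxy-3-methoxybenzyl)-5-[4-benzyloxy-3-methoxy-5-(4,4,5,5-tetramethyl-1,3,2-dioxaborolan-2-yl)phenyl]-4-(hydroxymethyl)oxolan-3-ol | COc1cc(C[C@@]2(O)CO[C@H](c3cc(OC)c(OCc4ccccc4)c(B4OC(C)(C)C(C)(C)O4)c3)[C@H]2CO)ccc1OCc1ccccc1 | intermediate
22 | (3R,4S)-4-(3-benzyloxy-4-methoxybenzyl)-3-{[3-bromo-5-methoxy-4-(oxan-2-yloxy)phenyl](hydroxy)methyl}-4-hydroxyoxolan-2-one (carbinol and acetal centres mixed) | COc1ccc(C[C@@]2(O)COC(=O)[C@@H]2C(O)c2cc(OC)c(OC3CCCCO3)c(Br)c2)cc1OCc1ccccc1 | intermediate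
23 | (2R,3S)-3-(3-benzyloxy-4-methoxybenzyl)-2-{[3-bromo-5-methoxy-4-(oxan-2-yloxy)phenyl](hydroxy)methyl}butane-1,3,4-triol (not isolated) | COc1ccc(C[C@@](O)(CO)[C@H](CO)C(O)c2cc(OC)c(OC3CCCCO3)c(Br)c2)cc1OCc1ccccc1 | intermediate
24 | (2R,3S)-3-(3-benzyloxy-4-methoxybenzyl)-2-[(3-bromo-4-hydroxy-5-methoxyphenyl)(hydroxy)methyl]butane-1,3,4-triol (not isolated) | COc1ccc(C[C@@](O)(CO)[C@H](CO)C(O)c2cc(OC)c(O)c(Br)c2)cc1OCc1ccccc1 | intermediate
25 | 4-[(2S,3S)-3-(3-benzyloxy-4-methoxybenzyl)-3,4-dihydroxy-2-(hydroxymethyl)butylidene]-2-bromo-6-methoxycyclohexa-2,5-dien-1-one (not isolated; alkene geometry open) | COC1=CC(=C[C@@H](CO)[C@](O)(CO)Cc2ccc(OC)c(OCc3ccccc3)c2)C=C(Br)C1=O | intermediate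
26 | 4-[(2S,3R,4S)-4-(3-benzyloxy-4-methoxybenzyl)-4-hydroxy-3-(hydroxymethyl)oxolan-2-yl]-2-bromo-6-methoxyphenol | COc1ccc(C[C@@]2(O)CO[C@H](c3cc(OC)c(O)c(Br)c3)[C@H]2CO)cc1OCc1ccccc1 | intermediate
27 | 2-bromo-4-[(2S,3R,4S)-4-(3-benzyloxy-4-methoxybenzyl)-4-hydroxy-3-(hydroxymethyl)oxolan-2-yl]-6-methoxyphenyl methanesulfonate | COc1ccc(C[C@@]2(O)CO[C@H](c3cc(OC)c(OS(C)(=O)=O)c(Br)c3)[C@H]2CO)cc1OCc1ccccc1 | intermediate
28 | tri-O-benzyl 5,5'-linked bis-oxolane, ring B O-mesyl, ring C O-benzyl, both oxolanes (2S,3R,4S) | COc1ccc(C[C@@]2(O)CO[C@H](c3cc(OC)c(OS(C)(=O)=O)c(-c4cc([C@H]5OC[C@](O)(Cc6ccc(OCc7ccccc7)c(OC)c6)[C@@H]5CO)cc(OC)c4OCc4ccccc4)c3)[C@H]2CO)cc1OCc1ccccc1 | intermediate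
29 | 5,5'-linked bis-oxolane, ring B O-mesyl, free phenols on rings A, C and D (key-step substrate) | COc1ccc(C[C@@]2(O)CO[C@H](c3cc(OC)c(OS(C)(=O)=O)c(-c4cc([C@H]5OC[C@](O)(Cc6ccc(O)c(OC)c6)[C@@H]5CO)cc(OC)c4O)c3)[C@H]2CO)cc1O | intermediate
30 | ring C p-quinone methide of 29, C3 and C4 of the opened oxolane unchanged (not isolated; alkene geometry open) | COc1ccc(C[C@@]2(O)CO[C@H](c3cc(OC)c(OS(C)(=O)=O)c(C4=CC(=C[C@@H](CO)[C@](O)(CO)Cc5ccc(O)c(OC)c5)C=C(OC)C4=O)c3)[C@H]2CO)cc1O | intermediate
31 | ring B mesylate of the target, (1S,2S,3S) tetralin and (2S,3R,4S) oxolane (key-step product) | COc1ccc(C[C@@]2(O)CO[C@H](c3cc(OC)c(OS(C)(=O)=O)c(-c4cc([C@H]5c6cc(O)c(OC)cc6C[C@@](O)(CO)[C@@H]5CO)cc(OC)c4O)c3)[C@H]2CO)cc1O | intermediate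
32 | CNP0252244.1 | COc1ccc(C[C@@]2(O)CO[C@H](c3cc(OC)c(O)c(-c4cc([C@H]5c6cc(O)c(OC)cc6C[C@@](O)(CO)[C@@H]5CO)cc(OC)c4O)c3)[C@H]2CO)cc1O | target

Total step count: 19. Longest linear sequence: 11 steps (1, 3, 4, 9, 10, 11, 12, 16, 17, 18, 19).

Steps most likely to fail

Step 9 (step 13 is the same reaction on the other lactone). The risk is poor facial selectivity: the aldehyde may add syn to the arylmethyl group if the solvated lithium alkoxide shields its own face, giving the C3 epimer. The fallback replaces kinetic by thermodynamic control. It sets out from 15 as obtained, whatever its C3 composition. Dess–Martin periodinane (NaHCO3, CH2Cl2, 0 °C) would oxidise the benzylic carbinol to the β-keto lactone (3S,4S)-3-[3-bromo-5-methoxy-4-(oxan-2-yloxy)benzoyl]-4-(4-benzyloxy-3-methoxybenzyl)-4-hydroxyoxolan-2-one F1. Its doubly activated C3–H should equilibrate (cat. Et3N) to the isomer with the aroyl group cis to the tertiary hydroxyl (hydrogen bond) and trans to the arylmethyl group. NaBH4 (THF–MeOH, −40 °C) would then reduce the ketone only and come back to 15, whose carbinol configuration again does not matter.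

Step 16. The risk is slow transmetalation at the ortho-substituted boronate, with protodeboronation in the aqueous base overtaking the coupling. The fallback uses tin instead of boron and needs no base or water. It sets out from 20: Me3SnSnMe3 and Pd(PPh3)4 in toluene at 100 °C would give the arylstannane (3S,4R,5S)-3-(4-benzyloxy-3-methoxybenzyl)-5-[4-benzyloxy-3-methoxy-5-(trimethylstannyl)phenyl]-4-(hydroxymethyl)oxolan-3-ol F2. A copper-assisted Stille coupling of F2 with 27 (Pd(PPh3)4, CuI, CsF, DMF, 45 °C) would come back to the route at 28.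

Step 18. The risk is loss of site control or of the intramolecular pathway: the second oxolane may ionise after all, or the long-lived quinone methide may be captured by another molecule and oligomerise. The fallback moves the ring reorganisation to a monomer that has only one oxolane. It sets out from 19:
- CF3CO2H (10 vol %) in CH2Cl2 would convert 19 into the bromo aryltetralin (1S,2S,3S)-7-benzyloxy-1-(3-bromo-4-hydroxy-5-methoxyphenyl)-3-hydroxy-2,3-bis(hydroxymethyl)-6-methoxytetralin F3.
- BnBr and K2CO3 in DMF would give its ring C benzyl ether F4.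
- Miyaura borylation (B2pin2, PdCl2(dppf), KOAc, dioxane, 90 °C) would give the pinacol boronate F5.
- Suzuki coupling of F5 with 27 (Pd(OAc)2, SPhos, K3PO4, dioxane–H2O, 80 °C) would give the tri-O-benzyl tetralin–oxolane mesylate F6.
- Hydrogenolysis of F6 (H2, Pd/C, EtOAc–MeOH) would come back to the route at 31.

Further compounds
F1 | step 9 | (3S,4S)-3-[3-bromo-5-methoxy-4-(oxan-2-yloxy)benzoyl]-4-(4-benzyloxy-3-methoxybenzyl)-4-hydroxyoxolan-2-one | COc1cc(C[C@@]2(O)COC(=O)[C@@H]2C(=O)c2cc(OC)c(OC3CCCCO3)c(Br)c2)ccc1OCc1ccccc1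
F2 | step 16 | (3S,4R,5S)-3-(4-benzyloxy-3-methoxybenzyl)-5-[4-benzyloxy-3-methoxy-5-(trimethylstannyl)phenyl]-4-(hydroxymethyl)oxolan-3-ol | COc1cc(C[C@@]2(O)CO[C@H](c3cc(OC)c(OCc4ccccc4)c([Sn](C)(C)C)c3)[C@H]2CO)ccc1OCc1ccccc1
F3 | step 18 | (1S,2S,3S)-7-benzyloxy-1-(3-bromo-4-hydroxy-5-methoxyphenyl)-3-hydroxy-2,3-bis(hydroxymethyl)-6-methoxytetralin | COc1cc(cc(Br)c1O)[C@H]1c2cc(OCc3ccccc3)c(OC)cc2C[C@@](O)(CO)[C@@H]1CO
F4 | step 18 | (1S,2S,3S)-7-benzyloxy-1-(4-benzyloxy-3-bromo-5-methoxyphenyl)-3-hydroxy-2,3-bis(hydroxymethyl)-6-methoxytetralin | COc1cc(cc(Br)c1OCc1ccccc1)[C@H]1c2cc(OCc3ccccc3)c(OC)cc2C[C@@](O)(CO)[C@@H]1CO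
F5 | step 18 | (1S,2S,3S)-7-benzyloxy-1-[4-benzyloxy-3-methoxy-5-(4,4,5,5-tetramethyl-1,3,2-dioxaborolan-2-yl)phenyl]-3-hydroxy-2,3-bis(hydroxymethyl)-6-methoxytetralin | COc1cc(cc(B2OC(C)(C)C(C)(C)O2)c1OCc1ccccc1)[C@H]1c2cc(OCc3ccccc3)c(OC)cc2C[C@@](O)(CO)[C@@H]1CO
F6 | step 18 | tri-O-benzyl ether of 31 (benzyl on the phenols of rings A, C and D; ring B O-mesyl) | COc1ccc(C[C@@]2(O)CO[C@H](c3cc(OC)c(OS(C)(=O)=O)c(-c4cc([C@H]5c6cc(OCc7ccccc7)c(OC)cc6C[C@@](O)(CO)[C@@H]5CO)cc(OC)c4OCc4ccccc4)c3)[C@H]2CO)cc1OCc1ccccc1
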